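**Strategy.** Everything rests on cutting C3 out of the C ring (O1–C2–C3–C4–C4a–C8a). The chromanone is traced back to a racemic 2-aryl-2-(iodomethyl)benzofuran-3(2H)-one. In one operation, iodine abstraction, a Dowd–Beckwith 1,2-acyl shift and hydrogen-atom transfer from a chiral thiol insert the CH2 group between C2 and the C4 carbonyl. This enlarges the five-membered ring to six, erases the quaternary centre and sets C2, so both enantiomers of the precursor converge on (2S). The step exploits that C2 bears O1 and the B-ring aryl group, which make the ring-expanded C2 radical much more stable than the primary radical. The 8-prenyl/5-OH pair comes from a para-Claisen–Cope shift.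

Key step: step 7

Remark 1: the sense of induction of the peptide thiol in step 7 cannot be predicted with certainty. It is assumed that the enantiomeric series of the catalyst (built from L- or D-amino acids) that transfers hydrogen to the Re face of C2 is used.
Remark 2: compounds 1, 3, 5 and 8 are taken as commercial.

Step 1
Reactants: 1 5-bromo-2-methoxyphenol
Product: 2 (5-bromo-2-methoxyphenoxy)triisopropylsilane
Conditions: TIPSCl, imidazole, DMF, rt
Reagents that add atoms: chlorotriisopropylsilane CC(C)[Si](Cl)(C(C)C)C(C)C
Why: Standard O-silylation of a phenol; the bulky aryl TIPS ether should survive the bases, the Lewis acids and the radical step that follow and is removable under non-basic conditions at the end.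

Step 2
Reactants: 3 4,6-dimethoxybenzofuran-3(2H)-one; 2 (5-bromo-2-methoxyphenoxy)triisopropylsilane
Product: 4 rac-4,6-dimethoxy-2-[4-methoxy-3-(triisopropylsilyloxy)phenyl]benzofuran-3(2H)-one
Conditions: Pd(OAc)2 (3 mol %), XPhos (6 mol %), K3PO4, toluene, 90 °C, Ar; degassed aq. NH4Cl
Reagents that add atoms: none
Why: Palladium-catalysed ketone α-arylation (oxidative addition of C–Br, binding of the deprotonated ketone, reductive elimination) should form the C2–aryl bond, with the bulky ligand and one equivalent of 2 limiting diarylation; C2 arises as a racemic, enolisable centre of no consequence, and 4 is handled under argon because it autoxidises easily.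

Step 3
Reactants: 4 rac-4,6-dimethoxy-2-[4-methoxy-3-(triisopropylsilyloxy)phenyl]benzofuran-3(2H)-one; 5 diiodomethane
Product: 6 rac-2-(iodomethyl)-4,6-dimethoxy-2-[4-methoxy-3-(triisopropylsilyloxy)phenyl]benzofuran-3(2H)-one
Conditions: NaH, THF–DMPU, 0 °C; CH2I2 (5 equiv), 0 °C to rt, dark, Ar
Reagents that add atoms: diiodomethane (5) ICI
Why: C-alkylation of the deprotonated ketone with the soft electrophile CH2I2, the usual way to prepare Dowd–Beckwith substrates, should give the quaternary C2 as a racemate, which is irrelevant because step 7 erases this centre; the product has no β-hydrogen, so HI cannot be lost.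

Step 4
Reactants: 6 rac-2-(iodomethyl)-4,6-dimethoxy-2-[4-methoxy-3-(triisopropylsilyloxy)phenyl]benzofuran-3(2H)-one
Product: 7 rac-4-hydroxy-2-(iodomethyl)-6-methoxy-2-[4-methoxy-3-(triisopropylsilyloxy)phenyl]benzofuran-3(2H)-one
Conditions: BCl3 (1.2 equiv), CH2Cl2, −78 to −10 °C; aq. NaHCO3
Reagents that add atoms: none
Why: Chelation-controlled ether cleavage: boron binds between the C3 carbonyl and the peri 4-OMe, so only this methyl ether should be cleaved while 6-OMe, the B-ring OMe, the silyl ether and the iodide stay intact at low temperature.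

Step 5
Reactants: 7 rac-4-hydroxy-2-(iodomethyl)-6-methoxy-2-[4-methoxy-3-(triisopropylsilyloxy)phenyl]benzofuran-3(2H)-one; 8 3-methylbut-2-en-1-ol
Product: 9 rac-2-(iodomethyl)-6-methoxy-4-(3-methylbut-2-enyloxy)-2-[4-methoxy-3-(triisopropylsilyloxy)phenyl]benzofuran-3(2H)-one
Conditions: PPh3, DIAD, THF, 0 °C to rt
Reagents that add atoms: 3-methylbut-2-en-1-ol (8) CC(C)=CCO
Why: Mitsunobu etherification alkylates the only free phenol at oxygen under neutral conditions, which spares the silyl ether, and the neopentyl-type iodide is inert to phosphine.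

Step 6
Reactants: 9 rac-2-(iodomethyl)-6-methoxy-4-(3-methylbut-2-enyloxy)-2-[4-methoxy-3-(triisopropylsilyloxy)phenyl]benzofuran-3(2H)-one
Product: 11 rac-4-hydroxy-2-(iodomethyl)-6-methoxy-7-(3-methylbut-2-enyl)-2-[4-methoxy-3-(triisopropylsilyloxy)phenyl]benzofuran-3(2H)-one, via ortho-dienone 10 (not isolated)
Conditions: Eu(fod)3 (10 mol %), PhCl, 90 °C, Ar, dark
Reagents that add atoms: none
Why: Lewis-acid-accelerated aromatic Claisen rearrangement to C5 gives 10, whose reverse-prenyl group is crowded between two oxygenated carbons and should move on by a Cope shift to C7, the position para to O4, before tautomerisation (para-Claisen–Cope, known for 5-O-prenyl flavonoids); this places the prenyl group next to O1 and frees the chelated OH in one step.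

Step 7
Reactants: 11 rac-4-hydroxy-2-(iodomethyl)-6-methoxy-7-(3-methylbut-2-enyl)-2-[4-methoxy-3-(triisopropylsilyloxy)phenyl]benzofuran-3(2H)-one
Product: 15 (2S)-5-hydroxy-7-methoxy-2-[4-methoxy-3-(triisopropylsilyloxy)phenyl]-8-(3-methylbut-2-enyl)chroman-4-one, via primary alkyl radical 12 (not isolated), via cyclopropyloxy radical 13 (not isolated), via chromanon-2-yl radical 14 (not isolated)
Conditions: 1,3-dimethylimidazol-2-ylidene borane (1.2 equiv), β-turn cysteine peptide thiol (10 mol %), V-70 (10 mol %), PhCF3 (0.01 M), 30 °C, Ar, dark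
Reagents that add atoms: none
Why: Proposed new method: a boryl radical abstracts iodine from 11, radical 12 adds 3-exo-trig to the C3 carbonyl (activated by the hydrogen bond from 4-OH) to give 13, β-scission of the old C2–C3 bond moves the acyl group onto the CH2 carbon and gives 14, and the thiol reduces 14 while the thiyl radical restarts the chain by abstracting hydrogen from the borane. The closest known reaction types are the Dowd–Beckwith ring expansion of α-(halomethyl) benzocyclic ketones, the thiol-catalysed (polarity-reversal) reduction of alkyl halides with NHC-boranes and the catalytic asymmetric hydrogen-atom transfer from peptide thiols to prochiral radicals, whose combination on a flavanone C2 radical has not been shown. No ring of the product is closed by a cyclisation: only the transient cyclopropane of 13 is closed (3-exo-trig), and the six-membered ring arises when the bond shared by the three- and five-membered rings breaks. C2 is the only new stereocentre and is set under catalyst control by hydrogen delivery to the Re face of planar 14, which can be held to the peptide by hydrogen bonds at C4=O/5-OH and by stacking on the B ring, so the racemic quaternary centre of 11 is funnelled into one configuration. The acyl shift must outrun direct reduction of 12, the neophyl-type 1,2-shift of the B ring and β-scission of the C2–O1 bond, which is served by high dilution, the low thiol loading, the poor hydrogen-donor ability of the borane towards alkyl radicals, the intrinsic order acyl > aryl for 1,2-shifts and the large stabilisation gained from 12 to 14. The hydridic borane is polarity-mismatched with nucleophilic 14, so the hydrogen should arrive through the chiral thiol, fast thiyl–borane transfer should prevent re-abstraction of the new C2–H, and the prenyl alkene should be spared because iodine abstraction is far faster than radical addition to a trisubstituted alkene.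

Step 8
Reactants: 15 (2S)-5-hydroxy-7-methoxy-2-[4-methoxy-3-(triisopropylsilyloxy)phenyl]-8-(3-methylbut-2-enyl)chroman-4-one
Product: 16 (2S)-5-hydroxy-2-(3-hydroxy-4-methoxyphenyl)-7-methoxy-8-(3-methylbut-2-enyl)chroman-4-one
Conditions: TBAF (1.1 equiv), AcOH (1.2 equiv), THF, 0 °C
Reagents that add atoms: none
Why: Fluoride-induced cleavage of the aryl silyl ether; the acetic acid buffer keeps the medium non-basic, so the retro-oxa-Michael opening that would racemise C2 is not triggered and the prenyl group is untouched.

**Compound list**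

1 | 5-bromo-2-methoxyphenol | COc1ccc(Br)cc1O | starting material
2 | (5-bromo-2-methoxyphenoxy)triisopropylsilane | COc1ccc(Br)cc1O[Si](C(C)C)(C(C)C)C(C)C | intermediate
3 | 4,6-dimethoxybenzofuran-3(2H)-one | COc1cc(OC)c2c(c1)OCC2=O | starting material
4 | rac-4,6-dimethoxy-2-[4-methoxy-3-(triisopropylsilyloxy)phenyl]benzofuran-3(2H)-one | COc1cc(OC)c2c(c1)OC(C2=O)c1ccc(OC)c(O[Si](C(C)C)(C(C)C)C(C)C)c1 | intermediate
5 | diiodomethane | ICI | starting material
6 | rac-2-(iodomethyl)-4,6-dimethoxy-2-[4-methoxy-3-(triisopropylsilyloxy)phenyl]benzofuran-3(2H)-one | COc1cc(OC)c2c(c1)OC(CI)(C2=O)c1ccc(OC)c(O[Si](C(C)C)(C(C)C)C(C)C)c1 | intermediate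
7 | rac-4-hydroxy-2-(iodomethyl)-6-methoxy-2-[4-methoxy-3-(triisopropylsilyloxy)phenyl]benzofuran-3(2H)-one | COc1cc(O)c2c(c1)OC(CI)(C2=O)c1ccc(OC)c(O[Si](C(C)C)(C(C)C)C(C)C)c1 | intermediate
8 | 3-methylbut-2-en-1-ol | CC(C)=CCO | starting material
9 | rac-2-(iodomethyl)-6-methoxy-4-(3-methylbut-2-enyloxy)-2-[4-methoxy-3-(triisopropylsilyloxy)phenyl]benzofuran-3(2H)-one | COc1cc(OCC=C(C)C)c2c(c1)OC(CI)(C2=O)c1ccc(OC)c(O[Si](C(C)C)(C(C)C)C(C)C)c1 | intermediate
10 | ortho-dienone, 2-(iodomethyl)-6-methoxy-5-(2-methylbut-3-en-2-yl)-2-[4-methoxy-3-(triisopropylsilyloxy)phenyl]benzofuran-3,4(2H,5H)-dione (diastereomer mixture, not isolated) | COC1=CC2=C(C(=O)C1C(C)(C)C=C)C(=O)C(CI)(O2)c1ccc(OC)c(O[Si](C(C)C)(C(C)C)C(C)C)c1 | intermediate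
11 | rac-4-hydroxy-2-(iodomethyl)-6-methoxy-7-(3-methylbut-2-enyl)-2-[4-methoxy-3-(triisopropylsilyloxy)phenyl]benzofuran-3(2H)-one | COc1cc(O)c2c(c1CC=C(C)C)OC(CI)(C2=O)c1ccc(OC)c(O[Si](C(C)C)(C(C)C)C(C)C)c1 | intermediate
12 | primary alkyl radical, (3-oxo-2-arylbenzofuran-2-yl)methyl radical from 11 (not isolated) | [CH2]C1(Oc2c(CC=C(C)C)c(OC)cc(O)c2C1=O)c1ccc(OC)c(O[Si](C(C)C)(C(C)C)C(C)C)c1 | intermediate
13 | cyclopropyloxy radical, 1a-arylcyclopropa[b]benzofuran-6b-oxyl (not isolated) | [O]C12CC1(c1ccc(OC)c(O[Si](C(C)C)(C(C)C)C(C)C)c1)Oc1c(CC=C(C)C)c(OC)cc(O)c12 | intermediate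
14 | chromanon-2-yl radical, ring-expanded 2-aryl-4-oxochroman-2-yl radical (not isolated) | COc1ccc([C]2CC(=O)c3c(O)cc(OC)c(CC=C(C)C)c3O2)cc1O[Si](C(C)C)(C(C)C)C(C)C | intermediate
15 | (2S)-5-hydroxy-7-methoxy-2-[4-methoxy-3-(triisopropylsilyloxy)phenyl]-8-(3-methylbut-2-enyl)chroman-4-one | COc1ccc([C@@H]2CC(=O)c3c(O)cc(OC)c(CC=C(C)C)c3O2)cc1O[Si](C(C)C)(C(C)C)C(C)C | intermediate
16 | (2S)-5-hydroxy-2-(3-hydroxy-4-methoxyphenyl)-7-methoxy-8-(3-methylbut-2-enyl)chroman-4-one | COc1ccc([C@@H]2CC(=O)c3c(O)cc(OC)c(CC=C(C)C)c3O2)cc1O | target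

Total step count: 8. Longest linear sequence: 8 steps (1 to 16).

**Steps most likely to fail**

**Step 7.** Several processes could defeat it:
- premature hydrogen transfer to the primary radical;
- a competing 1,2-aryl shift;
- loss of the phenoxyl radical by β-scission of C2–O1, followed by re-closure to the isoflavanone skeleton;
- insufficient facial discrimination in the hydrogen transfer.

Fallback with known chemistry: from 11 the ring expansion is run as a classical achiral Dowd–Beckwith reaction ((TMS)3SiH, AIBN, benzene, 80 °C) to give the racemic flavanone silyl ether F1. This is dehydrogenated with DDQ in dioxane to the flavone silyl ether F2. A copper-hydride-catalysed asymmetric conjugate reduction, a reaction known for chromones, then comes back to the route at 15. Its conditions are Cu(OAc)2, a chiral bisphosphine such as DTBM-SEGPHOS in the enantiomeric form that adds hydride to the Re face of C2, excess (EtO)2MeSiH, t-BuOH and toluene, followed by mild aqueous NH4F work-up.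

**Step 6.** The rearrangement may stop at the ortho stage by tautomerisation before the Cope shift. The C–I bond may also ionise with anisyl participation, or homolyse, on prolonged heating.

Fallback by cross-coupling instead of a sigmatropic shift: from 6, electrophilic iodination (NIS, cat. TFA, MeCN, 0 °C) at C7 of the dimethyl ether gives the 7-iodide F3. Stille coupling with tributyl(3-methylbut-2-enyl)stannane (Pd2(dba)3, AsPh3, DMF, 60 °C) gives the 7-prenyl dimethyl ether F4. Chelation-controlled cleavage of the 4-OMe group with BCl3 at −78 °C comes back to the route at 11, bypassing 7 and 9.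

**Step 3.** The ambident anion may be alkylated at oxygen instead of carbon, and a second displacement may bridge two molecules through the CH2 unit.

Fallback by aldol chemistry: from 4, addition to formaldehyde (aq. HCHO, cat. KHCO3, THF, rt) gives the 2-(hydroxymethyl) ketone F5. Iodination under Garegg–Samuelsson conditions (I2, PPh3, imidazole, toluene, 80 °C) comes back to the route at 6.

Further compounds
F1 | step 7 | rac-5-hydroxy-7-methoxy-2-[4-methoxy-3-(triisopropylsilyloxy)phenyl]-8-(3-methylbut-2-enyl)chroman-4-one | COc1ccc(C2CC(=O)c3c(O)cc(OC)c(CC=C(C)C)c3O2)cc1O[Si](C(C)C)(C(C)C)C(C)C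
F2 | step 7 | 5-hydroxy-7-methoxy-2-[4-methoxy-3-(triisopropylsilyloxy)phenyl]-8-(3-methylbut-2-enyl)-4H-chromen-4-one | COc1ccc(C2=CC(=O)c3c(O)cc(OC)c(CC=C(C)C)c3O2)cc1O[Si](C(C)C)(C(C)C)C(C)C
F3 | step 6 | rac-7-iodo-2-(iodomethyl)-4,6-dimethoxy-2-[4-methoxy-3-(triisopropylsilyloxy)phenyl]benzofuran-3(2H)-one | COc1cc(OC)c2c(c1I)OC(CI)(C2=O)c1ccc(OC)c(O[Si](C(C)C)(C(C)C)C(C)C)c1
F4 | step 6 | rac-2-(iodomethyl)-4,6-dimethoxy-7-(3-methylbut-2-enyl)-2-[4-methoxy-3-(triisopropylsilyloxy)phenyl]benzofuran-3(2H)-one | COc1cc(OC)c2c(c1CC=C(C)C)OC(CI)(C2=O)c1ccc(OC)c(O[Si](C(C)C)(C(C)C)C(C)C)c1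
F5 | step 3 | rac-2-(hydroxymethyl)-4,6-dimethoxy-2-[4-methoxy-3-(triisopropylsilyloxy)phenyl]benzofuran-3(2H)-one | COc1cc(OC)c2c(c1)OC(CO)(C2=O)c1ccc(OC)c(O[Si](C(C)C)(C(C)C)C(C)C)c1
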